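**Plan**

1. Ring carbons are numbered C1 (CH–OAng), C2 (CH2), C3 (CH–OAng), C4 (quaternary, CH3), C5, C6, C7 (CH), C8 (C=O), C9 (CH2), C10 (CH–CH3), C11 (quaternary, CH3 and CH2OH). The enabling feature is the cyclobutane C4–C5–C6–C7: with C4 bonded to C8 instead of C7, the six-membered ring C5–C6–C7–C8–C9–C10 is a norbornene bridged by C4, the adduct of a cyclopentadiene (C4, C5, C10, C9, C8) quaternary at C4 and an alkene C6=C7 held by the chain C3–C2–C1–C11.
2. Retrosynthesis: remove the angelates and the C10 methyl (cuprate); trade C4–C7 for C4–C8 (reverse 1,2-shift); cut C5–C6 and C7–C8 (retro-[4+2]); cut the chain at C6=C7, C1–C11 and C3–C2.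
3. Forward: the cyclopentanone comes first, then the chain is grown C3 → C1 → C11 → C6=C7. The norbornene ring and the seven-membered ring C1–C2–C3–C4–C5–C6–C11 close together, and the cyclobutane forms last.
4. Stereochemistry: C4 by auxiliary-controlled methylation, C3 by Brown allylation, C1 and C11 by iridium-catalysed tert-(hydroxy)prenylation. C5–C8 are set in the cycloaddition (exo tether, E-alkene gives endo boron); C7 is inverted and C4 retained in the shift; C10 by cuprate addition anti to the C4 methyl.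

Key step: step 18

Assumption: in steps 2, 6 and 9 the auxiliary, reagent or ligand antipode named is the one expected to give the drawn centre; if the sense proves opposite, the mirror-image auxiliary, reagent or ligand is used with no other change.

**Route**

Step 1
Reactants: 1 methyl 2-oxocyclopentane-1-carboxylate; 2 L-valine tert-butyl ester
Product: 3 tert-butyl N-[2-(methoxycarbonyl)cyclopent-1-en-1-yl]-L-valinate
Conditions: BF3·OEt2 (cat.), benzene, reflux, Dean–Stark
Reagents that add atoms: none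
Why: Acid-catalysed condensation of a β-keto ester with a primary amine gives the hydrogen-bonded enamino ester needed for chiral-enamine alkylation, and no stereocentre is formed.

Step 2
Reactants: 3 tert-butyl N-[2-(methoxycarbonyl)cyclopent-1-en-1-yl]-L-valinate
Product: 5 methyl (1R)-1-methyl-2-oxocyclopentane-1-carboxylate, via methylated ketimine 4 (not isolated)
Conditions: LiN(i-Pr)2, toluene, −78 °C; HMPA (1 equiv), MeI, −78 → −40 °C; then 1 M HCl, 0 → 20 °C
Reagents that add atoms: iodomethane (CI); water (O)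
Why: Koga-type chiral-enamine alkylation, in which the lithiated enamine is chelated by the valine ester so that MeI attacks one face of C4 (the toluene/HMPA regime is taken to give R, THF the antipode), and acid hydrolysis of the ketimine releases the quaternary keto ester and the auxiliary.

Step 3
Reactants: 5 methyl (1R)-1-methyl-2-oxocyclopentane-1-carboxylate
Product: 6 methyl (6R)-6-methyl-1,4-dioxaspiro[4.4]nonane-6-carboxylate
Conditions: ethylene glycol, TsOH (cat.), benzene, reflux, Dean–Stark
Reagents that add atoms: ethylene glycol (OCCO)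
Why: Acid-catalysed ketalisation masks the C8 ketone, and the quaternary C4 rules out epimerisation.

Step 4
Reactants: 6 methyl (6R)-6-methyl-1,4-dioxaspiro[4.4]nonane-6-carboxylate
Product: 7 [(6S)-6-methyl-1,4-dioxaspiro[4.4]nonan-6-yl]methanol
Conditions: LiAlH4, THF, 0 → 20 °C
Reagents that add atoms: none
Why: Hydride reduction of the hindered ester gives the neopentyl alcohol while the ketal is inert (the descriptor changes only through priorities).

Step 5
Reactants: 7 [(6S)-6-methyl-1,4-dioxaspiro[4.4]nonan-6-yl]methanol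
Product: 8 (6S)-6-methyl-1,4-dioxaspiro[4.4]nonane-6-carbaldehyde
Conditions: Dess–Martin periodinane, NaHCO3, CH2Cl2, 20 °C
Reagents that add atoms: none
Why: Buffered Dess–Martin oxidation gives the non-enolisable aldehyde without harming the ketal.

Step 6
Reactants: 8 (6S)-6-methyl-1,4-dioxaspiro[4.4]nonane-6-carbaldehyde
Product: 10 (1R)-1-[(6S)-6-methyl-1,4-dioxaspiro[4.4]nonan-6-yl]but-3-en-1-ol, via diisopinocampheylborinate ester 9 (not isolated)
Conditions: B-allylbis(isopinocampheyl)borane derived from (−)-α-pinene, Et2O, −78 °C; then NaOH, H2O2, 0 → 20 °C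
Reagents that add atoms: B-allylbis(isopinocampheyl)borane (C=CCB([C@H]1C[C@H]2C[C@@H]([C@@H]1C)C2(C)C)[C@H]1C[C@H]2C[C@@H]([C@@H]1C)C2(C)C)
Why: Brown allylation through a chair Zimmerman–Traxler transition state in which the isopinocampheyl groups choose the aldehyde face, so the C3 carbinol (R) is set by the reagent, which should override the bias of the α-quaternary centre.

Step 7
Reactants: 10 (1R)-1-[(6S)-6-methyl-1,4-dioxaspiro[4.4]nonan-6-yl]but-3-en-1-ol
Product: 11 (6S)-6-[(1R)-1-(benzyloxy)but-3-en-1-yl]-6-methyl-1,4-dioxaspiro[4.4]nonane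
Conditions: NaH, BnBr, Bu4NI (cat.), DMF, 0 → 20 °C
Reagents that add atoms: benzyl bromide (BrCc1ccccc1)
Why: Williamson etherification of the hindered secondary alkoxide under iodide catalysis.

Step 8
Reactants: 11 (6S)-6-[(1R)-1-(benzyloxy)but-3-en-1-yl]-6-methyl-1,4-dioxaspiro[4.4]nonane
Product: 13 (3R)-3-(benzyloxy)-3-[(6S)-6-methyl-1,4-dioxaspiro[4.4]nonan-6-yl]propan-1-ol, via ozonide 12 (not isolated)
Conditions: O3, CH2Cl2, −78 °C (Sudan Red 7B end-point); then NaBH4, EtOH, −78 → 20 °C
Reagents that add atoms: ozone ([O-][O+]=O)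
Why: Ozonolysis with reductive work-up shortens the allyl group by one carbon to the C1 primary alcohol, and the benzyl ether and ketal survive when the addition is stopped at the indicator end-point.

Step 9
Reactants: 13 (3R)-3-(benzyloxy)-3-[(6S)-6-methyl-1,4-dioxaspiro[4.4]nonan-6-yl]propan-1-ol; 14 2-methyl-2-vinyloxirane (isoprene monoxide, racemic)
Product: 15 (2R,3R,5R)-5-(benzyloxy)-2-methyl-5-[(6S)-6-methyl-1,4-dioxaspiro[4.4]nonan-6-yl]-2-vinylpentane-1,3-diol
Conditions: cyclometalated π-allyl iridium C,O-benzoate from [Ir(cod)Cl]2, (S)-Tol-BINAP, 4-cyano-3-nitrobenzoic acid and allyl acetate (5 mol%), K3PO4 (5 mol%), THF, 50 °C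
Reagents that add atoms: none
Why: Iridium-catalysed tert-(hydroxy)prenylation (Krische-type transfer-hydrogenative carbonyl allylation), in which the alcohol is dehydrogenated to the aldehyde and the (E)-σ-allyl iridium species from the vinyl epoxide adds through a closed chair transition state, setting the C1 carbinol and the quaternary C11 together with secondary OH anti to CH2OH and the absolute sense fixed by the ligand.

Step 10
Reactants: 15 (2R,3R,5R)-5-(benzyloxy)-2-methyl-5-[(6S)-6-methyl-1,4-dioxaspiro[4.4]nonan-6-yl]-2-vinylpentane-1,3-diol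
Product: 16 benzylidene acetal of 15 (2-phenyl-1,3-dioxane over the C1 oxygen and the CH2O carbon that will become C6; phenyl and the C1 side chain equatorial)
Conditions: PhCH(OMe)2, camphorsulfonic acid (cat.), CH2Cl2, 20 °C
Reagents that add atoms: benzaldehyde dimethyl acetal (COC(OC)c1ccccc1)
Why: Thermodynamic transacetalisation on the only 1,3-diol gives the six-membered acetal with phenyl equatorial.

Step 11
Reactants: 16 benzylidene acetal of 15
Product: 18 primary alcohol (vinyl of 16 replaced by CH2OH on C11), via ozonide 17 (not isolated)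
Conditions: O3, CH2Cl2, −78 °C (Sudan Red 7B end-point); then NaBH4, EtOH, −78 → 20 °C
Reagents that add atoms: ozone ([O-][O+]=O)
Why: Ozonolysis with reductive work-up converts the vinyl group into the hydroxymethyl arm of C11, so the two one-carbon arms of the quaternary centre are differentiated (one in the acetal, one free).

Step 12
Reactants: 18 primary alcohol
Product: 19 tert-butyldiphenylsilyl ether of 18
Conditions: TBDPSCl, imidazole, DMAP (cat.), DMF, 40 °C
Reagents that add atoms: tert-butyl(chloro)diphenylsilane (CC(C)(C)[Si](Cl)(c1ccccc1)c1ccccc1)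
Why: Silylation of the neopentyl primary alcohol gives an ether that should last until the final step.

Step 13
Reactants: 19 tert-butyldiphenylsilyl ether
Product: 20 (2S,3R,5R)-3,5-bis(benzyloxy)-2-[(tert-butyldiphenylsilyloxy)methyl]-2-methyl-5-[(6S)-6-methyl-1,4-dioxaspiro[4.4]nonan-6-yl]pentan-1-ol
Conditions: i-Bu2AlH, CH2Cl2, −78 → 0 °C; sodium potassium tartrate work-up
Reagents that add atoms: none
Why: Regioselective reductive opening of the benzylidene acetal, in which aluminium binds the less hindered primary oxygen so that the benzyl group stays on the secondary C1 oxygen and the future C6 carbinol is freed.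

Step 14
Reactants: 20 ketal alcohol
Product: 21 (2S)-2-[(1R,3R,4S)-1,3-bis(benzyloxy)-4-[(tert-butyldiphenylsilyloxy)methyl]-5-hydroxy-4-methylpentyl]-2-methylcyclopentan-1-one
Conditions: 1 M HCl, THF, 20 °C
Reagents that add atoms: water (O)
Why: Acid hydrolysis of the dioxolane returns the C8 ketone, and benzyl and TBDPS ethers are stable to dilute acid.

Step 15
Reactants: 21 keto alcohol
Product: 23 (2S,3R,5R)-3,5-bis(benzyloxy)-2-[(tert-butyldiphenylsilyloxy)methyl]-2-methyl-5-[(1S)-1-methyl-2-oxocyclopent-3-en-1-yl]pentanal, via keto aldehyde 22 (not isolated)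
Conditions: IBX (5 equiv), 4-methoxypyridine N-oxide (5 equiv), DMSO, 25 °C
Reagents that add atoms: none
Why: IBX oxidises the primary alcohol to the aldehyde and, as its N-oxide complex, dehydrogenates the cyclopentanone at C9–C10, the only enolisable side because C4 and C11 are quaternary.

Step 16
Reactants: 23 enone aldehyde
Product: 24 (5S)-5-[(1R,3R,4S,5E)-1,3-bis(benzyloxy)-4-[(tert-butyldiphenylsilyloxy)methyl]-4-methyl-6-(4,4,5,5-tetramethyl-1,3,2-dioxaborolan-2-yl)hex-5-en-1-yl]-5-methylcyclopent-2-en-1-one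
Conditions: CrCl2 (8 equiv), LiI (4 equiv), Cl2CHBpin (2 equiv), THF, 25 °C
Reagents that add atoms: 2-(dichloromethyl)-4,4,5,5-tetramethyl-1,3,2-dioxaborolane (ClC(Cl)B1OC(C)(C)C(C)(C)O1)
Why: Takai–Utimoto boron olefination, in which the geminal dichromium reagent adds to the aldehyde in preference to the enone and elimination gives the (E)-alkenyl boronate.

Step 17
Reactants: 24 enone alkenyl boronate
Product: 25 5-methyl-5-alkyl-1-(trimethylsiloxy)cyclopenta-1,3-diene carrying the (E)-alkenyl boronate chain (C4 S; chain as in 24)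
Conditions: TMSOTf, Et3N, CH2Cl2, −78 → 0 °C; non-aqueous work-up, used without chromatography
Reagents that add atoms: trimethylsilyl triflate (C[Si](C)(C)OS(=O)(=O)C(F)(F)F)
Why: Soft enolisation, in which the only acidic hydrogens of the O-silylated enone are at C5 (γ) because C4 is quaternary, so the 1-siloxy-diene C5=C10–C9=C8(OSi) forms regiospecifically.

Step 18
Reactants: 25 siloxy-diene alkenyl boronate
Product: 26 tricyclic norbornene adduct (six-membered ring C5–C6–C7–C8–C9=C10 bridged by C4; seven-membered ring C1–C2–C3–C4–C5–C6–C11; bridgehead C8–OSiMe3, endo C7–Bpin, C11 exo on C6)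
Conditions: PhMe (5 mM), 2,6-di-tert-butyl-4-methylphenol (cat.), 110 °C, sealed tube
Reagents that add atoms: none
Why: A thermal, concerted, suprafacial [4+2] cycloaddition of normal electron demand joins the 1-siloxy-diene C5=C10–C9=C8 to the tethered (E)-alkenyl boronate C6=C7, forming C5–C6 and C7–C8. The closest known reactions are intramolecular Diels–Alder reactions of cyclopentadienes tethered at a quaternary sp3 carbon and cycloadditions of vinyl boronates with cyclopentadienes. The norbornene six-membered ring closes by the cycloaddition itself, and the seven-membered ring closes because the four-atom tether C3–C2–C1–C11 links C4 to C6, which it can do only across the diene face syn to C3 and through an exo position on C6. C5 and C8 follow from which diene terminus meets C6 together with the C4 configuration, C6 from the exo tether, and C7 from the (E) geometry, which places boron trans to C11 and therefore endo. The selectivity required is regiochemical (C6 to C5, not to C8): the largest HOMO coefficient of the 1-siloxy-diene is at C5 and the larger LUMO coefficient of the alkenyl boronate at C6, and the other mode would press the quaternary C11 against the siloxy-bearing bridgehead. The quaternary C4 blocks 1,5-hydrogen shifts, so the diene cannot isomerise before it cyclises.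

Step 19
Reactants: 26 norbornene adduct
Product: 28 diol (bridgehead C8–OH, endo C7–OH), via trimethylsilyl ether alcohol 27 (not isolated)
Conditions: NaBO3·4H2O, THF/H2O (1:1), 20 °C; then K2CO3, MeOH, 20 °C
Reagents that add atoms: sodium perborate ([Na+].[Na+].O[B-]1(O)OO[B-](O)(O)OO1)
Why: Perborate oxidation of the C–B bond proceeds by 1,2-shift of C7 from boron to oxygen with retention, giving the endo alcohol, and basic methanolysis then removes the trimethylsilyl group whichever oxygen it sits on.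

Step 20
Reactants: 28 diol
Product: 29 endo C7 mesylate with free bridgehead C8–OH
Conditions: MsCl, Et3N, CH2Cl2, −20 → 0 °C
Reagents that add atoms: methanesulfonyl chloride (CS(=O)(=O)Cl)
Why: Sulfonylation through sulfene is selective for the secondary alcohol because the tertiary bridgehead hydroxyl does not react.

Step 21
Reactants: 29 hydroxy mesylate
Product: 30 tricyclic enone (cyclobutane C4–C5–C6–C7; C8 ketone conjugated with C9=C10; C1/C3 OBn; C11 CH2OTBDPS)
Conditions: KOt-Bu (1.2 equiv), THF, −40 → 0 °C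
Reagents that add atoms: none
Why: Proposed new method: the bridgehead alkoxide has its C8–C4 bond antiperiplanar (about 165°) to the endo C7–OMs bond, so C4 should migrate to C7 with inversion there and retention at C4 while C8 becomes the enone carbonyl (carbonyl formation and sulfonate loss pay for the cyclobutane; the vinyl bridge C9 is gauche and should not compete), the closest known reaction types being the base-induced type 1 semipinacol ring contraction of 2-sulfonyloxycyclopentanols to acylcyclobutanes and the pinacol-type shift of 1-alkoxybicyclo[2.2.2]oct-5-en-2-yl sulfonates to bicyclo[3.2.1]octenones.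

Step 22
Reactants: 30 tricyclic enone
Product: 31 C10-methyl ketone
Conditions: Me2CuLi (from CuI and MeLi), Et2O, −78 → −30 °C; aq. NH4Cl
Reagents that add atoms: lithium dimethylcuprate ([Li+].C[Cu-]C)
Why: Gilman cuprate conjugate addition, in which the C4 methyl overhangs one face of the C8–C9–C10 bridge (as the syn methyl does in verbenone) while C6 offers only hydrogen to the other, so the methyl should be delivered from the C6 side and give the C10 configuration of the target.

Step 23
Reactants: 31 C10-methyl ketone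
Product: 32 C1,C3-diol
Conditions: H2 (1 atm), Pd(OH)2/C, EtOAc/EtOH, 20 °C
Reagents that add atoms: none
Why: Hydrogenolysis removes both benzyl ethers while the ketone, the cyclobutane and the silyl ether are inert.

Step 24
Reactants: 32 C1,C3-diol; 33 angelic acid
Product: 35 bis-angelate silyl ether, via mixed anhydride 34 (not isolated)
Conditions: 33 (3 equiv), 2,4,6-trichlorobenzoyl chloride (3 equiv), Et3N (3.3 equiv), PhMe, 20 °C; then 32 (1 equiv), PhMe, 80 °C (no DMAP)
Reagents that add atoms: angelic acid as the second equivalent (C/C=C(/C)C(=O)O)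
Why: Yamaguchi-type esterification, in which each of the two hindered secondary alcohols takes the angeloyl group from one molecule of the mixed anhydride on heating (attack at the unshielded angeloyl carbonyl, so two molecules of 33 are consumed per molecule of 32), without the nucleophilic catalyst that would isomerise the Z ester to the tiglate.

Step 25
Reactants: 35 bis-angelate silyl ether
Product: 36 target CNP0287707.1
Conditions: HF·pyridine, pyridine, THF, 0 → 20 °C
Reagents that add atoms: none
Why: Buffered fluoride cleavage of the primary silyl ether, under conditions where angelates should neither isomerise nor migrate.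

**Compound list**

1 | methyl 2-oxocyclopentane-1-carboxylate | COC(=O)C1CCCC1=O | starting material
2 | L-valine tert-butyl ester | CC(C)[C@H](N)C(=O)OC(C)(C)C | starting material
3 | tert-butyl N-[2-(methoxycarbonyl)cyclopent-1-en-1-yl]-L-valinate | COC(=O)C1=C(N[C@@H](C(C)C)C(=O)OC(C)(C)C)CCC1 | intermediate
4 | methylated ketimine, tert-butyl N-[(2R)-2-(methoxycarbonyl)-2-methylcyclopentylidene]-L-valinate (formed in the flask) | C[C@]1(CCCC1=N[C@@H](C(C)C)C(=O)OC(C)(C)C)C(=O)OC | intermediate
5 | methyl (1R)-1-methyl-2-oxocyclopentane-1-carboxylate | C[C@]1(CCCC1=O)C(=O)OC | intermediate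
6 | methyl (6R)-6-methyl-1,4-dioxaspiro[4.4]nonane-6-carboxylate | C[C@]1(CCCC12OCCO2)C(=O)OC | intermediate
7 | [(6S)-6-methyl-1,4-dioxaspiro[4.4]nonan-6-yl]methanol | C[C@]1(CCCC12OCCO2)CO | intermediate
8 | (6S)-6-methyl-1,4-dioxaspiro[4.4]nonane-6-carbaldehyde | C[C@]1(CCCC12OCCO2)C=O | intermediate
9 | diisopinocampheylborinate ester of 10 (formed in the flask) | C[C@]1(CCCC12OCCO2)[C@H](OB([C@H]2C[C@H]3C[C@@H]([C@@H]2C)C3(C)C)[C@H]2C[C@H]3C[C@@H]([C@@H]2C)C3(C)C)CC=C | intermediate
10 | (1R)-1-[(6S)-6-methyl-1,4-dioxaspiro[4.4]nonan-6-yl]but-3-en-1-ol | C[C@]1(CCCC12OCCO2)[C@H](O)CC=C | intermediate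
11 | (6S)-6-[(1R)-1-(benzyloxy)but-3-en-1-yl]-6-methyl-1,4-dioxaspiro[4.4]nonane | C[C@]1(CCCC12OCCO2)[C@H](OCc2ccccc2)CC=C | intermediate
12 | ozonide (1,2,4-trioxolane) of 11 (formed in the flask) | C[C@]1(CCCC12OCCO2)[C@H](OCc2ccccc2)CC2OCOO2 | intermediate
13 | (3R)-3-(benzyloxy)-3-[(6S)-6-methyl-1,4-dioxaspiro[4.4]nonan-6-yl]propan-1-ol | C[C@]1(CCCC12OCCO2)[C@H](OCc2ccccc2)CCO | intermediate
14 | 2-methyl-2-vinyloxirane (isoprene monoxide, racemic) | CC1(C=C)CO1 | starting material
15 | (2R,3R,5R)-5-(benzyloxy)-2-methyl-5-[(6S)-6-methyl-1,4-dioxaspiro[4.4]nonan-6-yl]-2-vinylpentane-1,3-diol | C[C@]1(CCCC12OCCO2)[C@H](OCc2ccccc2)C[C@@H](O)[C@](C)(C=C)CO | intermediate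
16 | benzylidene acetal of 15 (2-phenyl-1,3-dioxane, phenyl and C1 side chain equatorial) | C[C@]1(CCCC12OCCO2)[C@H](OCc2ccccc2)C[C@H]2O[C@@H](c3ccccc3)OC[C@@]2(C)C=C | intermediate
17 | ozonide of 16 (formed in the flask) | C[C@]1(CCCC12OCCO2)[C@H](OCc2ccccc2)C[C@H]2O[C@@H](c3ccccc3)OC[C@@]2(C)C2OCOO2 | intermediate
18 | 5-(hydroxymethyl)-5-methyl-2-phenyl-1,3-dioxane alcohol | C[C@]1(CCCC12OCCO2)[C@H](OCc2ccccc2)C[C@H]2O[C@@H](c3ccccc3)OC[C@@]2(C)CO | intermediate
19 | tert-butyldiphenylsilyl ether of 18 | C[C@]1(CCCC12OCCO2)[C@H](OCc2ccccc2)C[C@H]2O[C@@H](c3ccccc3)OC[C@@]2(C)CO[Si](c3ccccc3)(c3ccccc3)C(C)(C)C | intermediate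
20 | (2S,3R,5R)-3,5-bis(benzyloxy)-2-[(tert-butyldiphenylsilyloxy)methyl]-2-methyl-5-[(6S)-6-methyl-1,4-dioxaspiro[4.4]nonan-6-yl]pentan-1-ol | C[C@]1(CCCC12OCCO2)[C@H](OCc2ccccc2)C[C@@H](OCc2ccccc2)[C@](C)(CO[Si](c2ccccc2)(c2ccccc2)C(C)(C)C)CO | intermediate
21 | (2S)-2-[(1R,3R,4S)-1,3-bis(benzyloxy)-4-[(tert-butyldiphenylsilyloxy)methyl]-5-hydroxy-4-methylpentyl]-2-methylcyclopentan-1-one | C[C@]1(CCCC1=O)[C@H](OCc2ccccc2)C[C@@H](OCc2ccccc2)[C@](C)(CO[Si](c2ccccc2)(c2ccccc2)C(C)(C)C)CO | intermediate
22 | keto aldehyde (saturated cyclopentanone, C6 aldehyde; formed in the flask) | C[C@]1(CCCC1=O)[C@H](OCc2ccccc2)C[C@@H](OCc2ccccc2)[C@](C)(CO[Si](c2ccccc2)(c2ccccc2)C(C)(C)C)C=O | intermediate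
23 | (2S,3R,5R)-3,5-bis(benzyloxy)-2-[(tert-butyldiphenylsilyloxy)methyl]-2-methyl-5-[(1S)-1-methyl-2-oxocyclopent-3-en-1-yl]pentanal | C[C@]1(CC=CC1=O)[C@H](OCc2ccccc2)C[C@@H](OCc2ccccc2)[C@](C)(CO[Si](c2ccccc2)(c2ccccc2)C(C)(C)C)C=O | intermediate
24 | (5S)-5-[(1R,3R,4S,5E)-1,3-bis(benzyloxy)-4-[(tert-butyldiphenylsilyloxy)methyl]-4-methyl-6-(pinacolboryl)hex-5-en-1-yl]-5-methylcyclopent-2-en-1-one | C[C@]1(CC=CC1=O)[C@H](OCc2ccccc2)C[C@@H](OCc2ccccc2)[C@](C)(CO[Si](c2ccccc2)(c2ccccc2)C(C)(C)C)/C=C/B2OC(C)(C)C(C)(C)O2 | intermediate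
25 | 5-methyl-5-alkyl-1-(trimethylsiloxy)cyclopenta-1,3-diene with tethered (E)-alkenyl boronate | C[C@]1(C=CC=C1O[Si](C)(C)C)[C@H](OCc2ccccc2)C[C@@H](OCc2ccccc2)[C@](C)(CO[Si](c2ccccc2)(c2ccccc2)C(C)(C)C)/C=C/B2OC(C)(C)C(C)(C)O2 | intermediate
26 | tricyclic norbornene adduct (bridgehead C8–OSiMe3, endo C7–Bpin, C11 exo on C6) | c4ccccc4CO[C@@H]1C[C@@H](OCc4ccccc4)[C@]2(C)[C@@H]3[C@@H]([C@@H](B5OC(C)(C)C(C)(C)O5)[C@@]2(O[Si](C)(C)C)C=C3)[C@@]1(C)CO[Si](c4ccccc4)(c4ccccc4)C(C)(C)C | intermediate
27 | endo C7 alcohol with bridgehead trimethylsilyl ether (formed in the flask) | c4ccccc4CO[C@@H]1C[C@@H](OCc4ccccc4)[C@]2(C)[C@@H]3[C@@H]([C@@H](O)[C@@]2(O[Si](C)(C)C)C=C3)[C@@]1(C)CO[Si](c4ccccc4)(c4ccccc4)C(C)(C)C | intermediate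
28 | norbornene diol (bridgehead C8–OH, endo C7–OH) | c4ccccc4CO[C@@H]1C[C@@H](OCc4ccccc4)[C@]2(C)[C@@H]3[C@@H]([C@@H](O)[C@@]2(O)C=C3)[C@@]1(C)CO[Si](c4ccccc4)(c4ccccc4)C(C)(C)C | intermediate
29 | endo C7 mesylate, bridgehead C8–OH | c4ccccc4CO[C@@H]1C[C@@H](OCc4ccccc4)[C@]2(C)[C@@H]3[C@@H]([C@@H](OS(C)(=O)=O)[C@@]2(O)C=C3)[C@@]1(C)CO[Si](c4ccccc4)(c4ccccc4)C(C)(C)C | intermediate
30 | tricyclic enone (cyclobutane C4–C5–C6–C7, C8 ketone, C9=C10) | c4ccccc4CO[C@@H]1C[C@@H](OCc4ccccc4)[C@]2(C)[C@@H]3[C@@H]([C@H]2C(=O)C=C3)[C@@]1(C)CO[Si](c4ccccc4)(c4ccccc4)C(C)(C)C | intermediate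
31 | C10-methyl tricyclic ketone, bis-benzyl ether | c4ccccc4CO[C@@H]1C[C@@H](OCc4ccccc4)[C@]2(C)[C@@H]3[C@@H]([C@H]2C(=O)C[C@H]3C)[C@@]1(C)CO[Si](c4ccccc4)(c4ccccc4)C(C)(C)C | intermediate
32 | C1,C3-diol, primary TBDPS ether | O[C@@H]1C[C@@H](O)[C@]2(C)[C@@H]3[C@@H]([C@H]2C(=O)C[C@H]3C)[C@@]1(C)CO[Si](c4ccccc4)(c4ccccc4)C(C)(C)C | intermediate
33 | angelic acid, (Z)-2-methylbut-2-enoic acid | C/C=C(/C)C(=O)O | starting material
34 | angelic 2,4,6-trichlorobenzoic anhydride (formed in the flask) | C/C=C(/C)C(=O)OC(=O)c1c(Cl)cc(Cl)cc1Cl | intermediate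
35 | C1,C3-bis-angelate, primary TBDPS ether | C/C=C(/C)C(=O)O[C@@H]1C[C@@H](OC(=O)/C(C)=C\C)[C@]2(C)[C@@H]3[C@@H]([C@H]2C(=O)C[C@H]3C)[C@@]1(C)CO[Si](c4ccccc4)(c4ccccc4)C(C)(C)C | intermediate
36 | CNP0287707.1 (C1,C3-bis-angelate with free primary alcohol) | C/C=C(/C)C(=O)O[C@@H]1C[C@@H](OC(=O)/C(C)=C\C)[C@]2(C)[C@@H]3[C@@H]([C@H]2C(=O)C[C@H]3C)[C@@]1(C)CO | target

**Count**

Total steps: 25. Longest linear sequence: 25 steps (1 → 36; the route is fully linear).

**Steps most likely to fail**

1. Step 21 (Proposed new method). The alkoxide may fail to trigger ionisation, lose the sulfonyl group by attack at sulfur, or let the vinyl bridge C9 migrate in place of C4. The fallback uses known chemistry and a different trigger; it sets out from adduct 26 and comes back at enone 30. Stereoretentive amination of the secondary pinacol boronate with lithiated O-methylhydroxylamine (MeONH2, n-BuLi, THF, −78 → 60 °C; 1,2-metallate shift with retention) gives the endo amine F1. K2CO3/MeOH removes the silyl group to give the amino alcohol F2. Diazotisation (NaNO2, aqueous AcOH, 0 °C) then effects a Tiffeneau–Demjanov-type semipinacolic deamination: dinitrogen leaves from the endo position, anti to the C8–C4 bond, and the hydroxyl-bearing C8 becomes the ketone of 30.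

2. Step 18 (key step). Closure of the seven-membered ring may be slow enough for the silyl dienol ether to decompose, or the weakly polarised boronate may give poor regiocontrol. The fallback swaps the dienophile for an acrylate, which is far more reactive and strongly directs its β-carbon (C6) to C5 of a 1-siloxy-diene; it sets out from aldehyde 23 and comes back at enone 30. Wittig olefination with allyl (triphenylphosphoranylidene)acetate (PhMe, 90 °C; the enone is untouched) gives the (E)-enoate F3. Et3SiOTf/Et3N gives the triethylsilyl dienol ether F4, which on heating gives the cycloadduct F5 with the ester endo on C7. Pd(PPh3)4/morpholine frees the acid F6. Curtius rearrangement (diphenylphosphoryl azide, Et3N, PhMe, 80 °C; then aqueous LiOH on the isocyanate) gives the endo amine F7 with retention. NaNO2 in aqueous AcOH then gives the same deaminative 1,2-shift, the silyl ether oxygen assisting and losing silicon, to reach 30.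

3. Step 24. Acylation of two neopentyl-type secondary alcohols may stall at the mono-ester, and forcing it risks Z → E isomerisation to tiglates. The fallback builds the Z alkene after the ester bond is made; it sets out from diol 32 and comes back at 35. Carbodiimide coupling (DCC, DMAP) with 2-[bis(2,2,2-trifluoroethoxy)phosphoryl]propanoic acid gives the bis(phosphonate) ester F8. Still–Gennari olefination (KN(SiMe3)2, 2 equiv, 18-crown-6, THF, −78 °C; acetaldehyde) gives both (Z)-2-methylbut-2-enoates; the phosphonate C–H bonds are far more acidic than the ketone α-hydrogens, so two equivalents of base should leave the ketone alone.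

**Further compounds**

F1 | step 21 | endo C7 amine with bridgehead trimethylsilyl ether | c4ccccc4CO[C@@H]1C[C@@H](OCc4ccccc4)[C@]2(C)[C@@H]3[C@@H]([C@@H](N)[C@@]2(O[Si](C)(C)C)C=C3)[C@@]1(C)CO[Si](c4ccccc4)(c4ccccc4)C(C)(C)C
F2 | step 21 | endo C7 amino, bridgehead C8 alcohol | c4ccccc4CO[C@@H]1C[C@@H](OCc4ccccc4)[C@]2(C)[C@@H]3[C@@H]([C@@H](N)[C@@]2(O)C=C3)[C@@]1(C)CO[Si](c4ccccc4)(c4ccccc4)C(C)(C)C
F3 | step 18 | allyl (E)-enoate of the enone aldehyde | C[C@]1(CC=CC1=O)[C@H](OCc2ccccc2)C[C@@H](OCc2ccccc2)[C@](C)(CO[Si](c2ccccc2)(c2ccccc2)C(C)(C)C)/C=C/C(=O)OCC=C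
F4 | step 18 | 1-(triethylsiloxy)cyclopentadiene with tethered allyl (E)-enoate | C[C@]1(C=CC=C1O[Si](CC)(CC)CC)[C@H](OCc2ccccc2)C[C@@H](OCc2ccccc2)[C@](C)(CO[Si](c2ccccc2)(c2ccccc2)C(C)(C)C)/C=C/C(=O)OCC=C
F5 | step 18 | norbornene cycloadduct, endo C7 allyl ester, bridgehead triethylsilyl ether | c4ccccc4CO[C@@H]1C[C@@H](OCc4ccccc4)[C@]2(C)[C@@H]3[C@@H]([C@@H](C(=O)OCC=C)[C@@]2(O[Si](CC)(CC)CC)C=C3)[C@@]1(C)CO[Si](c4ccccc4)(c4ccccc4)C(C)(C)C
F6 | step 18 | endo C7 carboxylic acid | c4ccccc4CO[C@@H]1C[C@@H](OCc4ccccc4)[C@]2(C)[C@@H]3[C@@H]([C@@H](C(=O)O)[C@@]2(O[Si](CC)(CC)CC)C=C3)[C@@]1(C)CO[Si](c4ccccc4)(c4ccccc4)C(C)(C)C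
F7 | step 18 | endo C7 amine with bridgehead triethylsilyl ether | c4ccccc4CO[C@@H]1C[C@@H](OCc4ccccc4)[C@]2(C)[C@@H]3[C@@H]([C@@H](N)[C@@]2(O[Si](CC)(CC)CC)C=C3)[C@@]1(C)CO[Si](c4ccccc4)(c4ccccc4)C(C)(C)C
F8 | step 24 | C1,C3-bis[2-(bis(2,2,2-trifluoroethoxy)phosphoryl)propanoate] (phosphonate α-carbons unassigned) | CC(C(=O)O[C@@H]1C[C@@H](OC(=O)C(C)P(=O)(OCC(F)(F)F)OCC(F)(F)F)[C@]2(C)[C@@H]3[C@@H]([C@H]2C(=O)C[C@H]3C)[C@@]1(C)CO[Si](c4ccccc4)(c4ccccc4)C(C)(C)C)P(=O)(OCC(F)(F)F)OCC(F)(F)F
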